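In a closed flask nothing leaves, so, taking one reagent per substrate molecule, what starting material and second substrate have lost together equals what reagent has lost.

| flask | starting material | reagent | second substrate | catalyst | remark | time |
|---|---|---|---|---|---|---|
| noon | 12 mM | 12.6 mM | 12 mM | 12 µM | the very flask that is asked about, followed so far |  |
| flask | 12 mM | 12.6 mM | 12.0 mM | 12 µM |  | 5.0 h |

noon run (percent of the starting material charged)

| time / min | target / % | starting material / % |
|---|---|---|
| 20.0 | 37.3 | 51.1 |
| 25.0 | 39.4 | 49.1 |
| 30.0 | 42.7 | 44.8 |
| 40.0 | 45.6 | 42.8 |
| 50.0 | 46.1 | 39.7 |
| 80.0 | 46.1 | 39.0 |
| 90.0 | 48.0 | 36.1 |

(standard deviation of a reading: 1 percentage point)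



* time, not beyond 5.0 h, at which the flask holds most target
* the amount of target, in percent of the starting material charged, at that time

I carry one number, 52.5%, the cover: the share of each substrate's charge that is served when reagent splits evenly between the two. It is the zero of my scale, and it marks reagent as the limiting reagent, 12.6 mM against 24.0 mM of substrates. An even split costs starting material 6.30 mM, but the last noon reading, 36.1% left at 90.0 min, means 7.67 mM lost, more than that, so I read starting material as the favoured substrate, within a scatter of 1 percentage point.

Its loss, as a fraction of charge, reads 1.47 h⁻¹ over the first 20.0 min and 0.0540 h⁻¹ between 50.0 min and 90.0 min, a fall by a factor of 27.2, while starting material itself falls by a factor of 1.99. If the rate goes with [starting material][reagent], these readings put the drop in [reagent] at a factor of 13.6, which, counted roughly from the charge and resting on a late rate read from scattered readings, leaves about 0.925 mM, less than the even share. So I commit to a peak near 1.5 h at about 48.0%.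

The weak link is the unseen second substrate, which on this balance has taken the rest of the reagent. The balance asks 33.4% of its charge, less than the cover, which restates the favour I read for starting material and is no independent check, and I have no reading of the catalyst's state.

The forecast differs from me, with 51% at 5 h: “The target should therefore creep upward to the end of the window”.

The flask peaks at 1.31 h with 46.7%, when reagent stands at 5.20% of its charge.

    starting material + reagent + catalyst ⇌ catalyst + target (K = 1900 M⁻¹, k = 5000 M⁻² s⁻¹)
    second substrate + reagent + catalyst → catalyst + second product (k = 2700 M⁻² s⁻¹)
    starting material + reagent → uncatalysed product (k = 0.0180 M⁻¹ s⁻¹)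

At that time the two substrates have lost on average 49.8% of their charges, against the cover of 52.5%. The neighbouring flask with 21 mM of reagent has a cover of 87.5%; by 5.00 h its substrates have lost on average 82.9%, and its best target is 64.9%, more than this flask gives.

The readings are simulated for an exercise; the scatter is artificial.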